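The route rests on cutting the C2–C3 bond of 1-(4-hydroxy-3-methoxyphenyl)hexadecane-3,5-dione (C1 is the benzylic CH2), the bond between the ethylene tether and the nearer carbonyl carbon. One rhodium-catalysed intermolecular hydroacylation adds the formyl C–H bond of 3-oxotetradecanal across the vinyl group of commercial 4-vinylguaiacol. This forms C2–C3 and C1–H with full atom economy and no protecting group. The step exploits the 1,3-relationship between the C5 ketone oxygen and C3: this oxygen holds rhodium in a five-membered acyl chelate and suppresses decarbonylation. The guaiacol ring on C1 identifies C1–C2 as a former styrene double bond. The precursors are thus an enolised β-keto aldehyde and a vinylphenol.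

Key step: step 2

Assumption: 3 and 5 are drawn as keto tautomers. Both are expected to exist largely as hydrogen-bonded enols, which does not change the connectivity.

Step 1
Reactants: 1 2-tridecanone
Product: 3 3-oxotetradecanal, via lithium tridec-1-en-2-olate 2 (not isolated)
Conditions: LiN(iPr)2 (commercial solution, 1.1 equiv), THF, −78 °C; HCO2CH2CF3 (1.3 equiv), −78 to 0 °C; 1 M aq HCl work-up; 3 kept cold and used promptly
Reagents that add atoms: 2,2,2-trifluoroethyl formate, O=COCC(F)(F)F; lithium diisopropylamide, CC(C)[N-]C(C)C.[Li+] (supplies the lithium of 2)
Why: Kinetic deprotonation at the methyl group, then a crossed Claisen-type formylation with the highly electrophilic trifluoroethyl formate, is fast at low temperature, and the product is at once held as its stabilised lithium enolate, which locks the regiochemistry until the acidic quench; no stereocenter is formed.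

Step 2
Reactants: 3 3-oxotetradecanal; 4 2-methoxy-4-vinylphenol (4-vinylguaiacol)
Product: 5 [12]-gingerdione, 1-(4-hydroxy-3-methoxyphenyl)hexadecane-3,5-dione
Conditions: [Rh(nbd)2]BF4 (5 mol %, nbd = norbornadiene), Cy2PCH2PCy2 (5 mol %), degassed acetone, brief H2 purge then Ar; 4 (1.5 equiv), slow addition of 3, 55 °C
Reagents that add atoms: none
Why: The cationic monovalent rhodium diphosphine fragment binds 3 through the C5 ketone oxygen and adds oxidatively into the formyl C–H bond to give a five-membered O-chelated acyl hydride of trivalent rhodium; alkene 4 then coordinates, the hydride migrates to the benzylic carbon C1, and reductive elimination of the primary alkyl with the acyl group forms the C2–C3 bond and returns the catalyst. The closest known reaction type is the chelation-assisted rhodium-catalysed intermolecular hydroacylation of terminal alkenes, established for β-keto, β-ester and β-amido aldehydes, for β-sulfanyl aldehydes and for salicylaldehydes, of which the enol form of 3 is the open-chain analogue. No ring of the product is closed and no stereocenter is created; the only ring involved is the transient rhodacycle (Rh, C3, C4, C5, O). The step needs linear over branched regioselectivity, which should come from reversible hydride insertion combined with faster reductive elimination from the unhindered primary alkyl in the crowded pocket of the small-bite-angle Cy2PCH2PCy2 ligand, and from the electron-rich guaiacol ring, which disfavours a benzylic rhodium alkyl. It also needs hydroacylation to outrun decarbonylation and self-condensation of 3, which the chelate, the excess of 4 and the slow addition of 3 should ensure. The phenol of 4 lies para to the vinyl group, so it cannot steer the metal towards the branched isomer, and it is inert in the neutral, base-free medium.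

Compound list
1 | 2-tridecanone | CCCCCCCCCCCC(C)=O | starting material
2 | lithium tridec-1-en-2-olate | CCCCCCCCCCCC(=C)[O-].[Li+] | intermediate
3 | 3-oxotetradecanal | CCCCCCCCCCCC(=O)CC=O | intermediate
4 | 2-methoxy-4-vinylphenol (4-vinylguaiacol) | C=Cc1ccc(O)c(OC)c1 | starting material
5 | [12]-gingerdione, 1-(4-hydroxy-3-methoxyphenyl)hexadecane-3,5-dione | CCCCCCCCCCCC(=O)CC(=O)CCc1ccc(O)c(OC)c1 | target

Total step count: 2
Longest linear sequence: 2

Steps most likely to fail (the route holds only two steps, so both are ranked):

1. Step 2. Several processes may hurt the hydroacylation.
- The electron-rich styrene may insert slowly, or insert towards the benzylic position.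
- The vinylphenol may oligomerise under acid or radical initiation.
- The aldehyde may self-condense or decarbonylate while it waits for the alkene.

The fallback runs from 3 back to 5. It replaces the alkene with a terminal aryl alkyne, the most reactive and most reliably linear-selective partner of this catalyst class, and it masks the phenol. Purchased 4-(benzyloxy)-3-methoxybenzaldehyde F1 would be converted by Seyferth–Gilbert homologation (dimethyl (1-diazo-2-oxopropyl)phosphonate, K2CO3, MeOH, room temperature) into 1-(benzyloxy)-4-ethynyl-2-methoxybenzene F2. Hydroacylation of F2 with 3 under the same [Rh(nbd)2]BF4/diphosphine catalysis still forms the C2–C3 bond. By syn addition of hydrogen and acyl it should give (1E)-1-[4-(benzyloxy)-3-methoxyphenyl]hexadec-1-ene-3,5-dione F3. Treatment with H2 (1 atm), Pd/C in EtOAc would then saturate the C1–C2 double bond and cleave the benzyl ether in one operation to reach 5.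

2. Step 1. Proton transfer between enolate 2 and the more acidic product may erode conversion and regiochemical purity. The free β-keto aldehyde may also cyclotrimerise or oligomerise during isolation and storage.

The fallback runs from 1 back to 3. It replaces the basic Claisen formylation with a Lewis-acid Mukaiyama-type reaction that delivers a storable masked aldehyde. The kinetic enolate of 1 (LiN(iPr)2, THF, −78 °C) would be trapped with Me3SiCl to give trimethyl(tridec-1-en-2-yloxy)silane F4. Reaction of F4 with HC(OMe)3 and catalytic Me3SiOSO2CF3 in CH2Cl2 at −78 °C should give 1,1-dimethoxytetradecan-3-one F5. Dilute aq HCl in THF would release 3 immediately before step 2.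

Further compounds
F1 | step 2 | 4-(benzyloxy)-3-methoxybenzaldehyde | COc1cc(C=O)ccc1OCc1ccccc1
F2 | step 2 | 1-(benzyloxy)-4-ethynyl-2-methoxybenzene | C#Cc1ccc(OCc2ccccc2)c(OC)c1
F3 | step 2 | (1E)-1-[4-(benzyloxy)-3-methoxyphenyl]hexadec-1-ene-3,5-dione | CCCCCCCCCCCC(=O)CC(=O)/C=C/c1ccc(OCc2ccccc2)c(OC)c1
F4 | step 1 | trimethyl(tridec-1-en-2-yloxy)silane | CCCCCCCCCCCC(=C)O[Si](C)(C)C
F5 | step 1 | 1,1-dimethoxytetradecan-3-one | CCCCCCCCCCCC(=O)CC(OC)OC
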